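**Plan**

- Retrosynthetic cuts: the side chain at C1′=C2′ (olefination of a C3 aldehyde that comes from a C3 methyl group); the pyridine ring at N2–C3 and C4–C4a ([4+2]); the five-membered ring at C1–C7a, C7a=C4a (metathesis) and C7–C7a; last, C5–C6 (aldol).
- Forward order: C5–C6 is joined first, the cyclopentenone ring is closed by metathesis, C1 and N2 are attached, the pyridine ring is closed last, and the dienyl chain is joined at the end.
- Enabling feature: N2, C1, C7a and C4a already form a 1-azadiene whose C7a=C4a bond lies in the cyclopentenone ring, with the C7 ketone on C7a as a second activating group, so the pyridine ring lacks only the two-carbon unit C3–C4.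
- Stereochemistry: C6 from (R)-lactic acid by self-regeneration of the stereocentre; C5 from the aldol transition state; C5′ from (S)-2-methylbutan-1-ol; both E-alkenes from Wittig and Julia–Kocienski olefination.

Key step: step 13

Remark: atom labels C1–C7a follow the 5H-cyclopenta[c]pyridine numbering of the target (N2, side chain on C3, carbinol C5, acetoxy C6, ketone C7) and are kept for the corresponding atoms of every precursor.

**Route**

Step 1
Reactants: 1 (R)-lactic acid
Product: 2 (2R,5R)-2-tert-butyl-5-methyl-1,3-dioxolan-4-one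
Conditions: t-BuCHO, TsOH·H2O (cat.), H2SO4 (cat.), pentane, reflux, Dean–Stark; crystallisation from pentane at –78 °C
Reagents that add atoms: pivalaldehyde, CC(C)(C)C=O
Why: Acid-catalysed acetalisation of the α-hydroxy acid should favour the cis dioxolanone, in which tert-butyl and methyl lie on the same face, and crystallisation should remove the trans isomer, so the acetal centre (2R) is set by the lactate centre.

Step 2
Reactants: 3 (trimethylsilyl)acetylene; 4 dimethyl oxalate
Product: 6 methyl 2-oxo-4-(trimethylsilyl)but-3-ynoate, via lithium acetylide 5 (not isolated)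
Conditions: n-BuLi, THF, –78 °C; cannulation into 4 (2.5 equiv), THF, –78 °C; AcOH
Reagents that add atoms: none
Why: Acylation of a lithium acetylide with an oxalate diester, where inverse addition to excess oxalate at low temperature should hold the tetrahedral adduct until the quench and so prevent double addition.

Step 3
Reactants: 2 (2R,5R)-2-tert-butyl-5-methyl-1,3-dioxolan-4-one; 6 methyl 2-oxo-4-(trimethylsilyl)but-3-ynoate
Product: 9 methyl (2R)-2-[(2R,4S)-2-tert-butyl-4-methyl-5-oxo-1,3-dioxolan-4-yl]-2-hydroxybut-3-ynoate, via lithium enolate 7 (not isolated), via silylalkyne aldol adduct 8 (not isolated)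
Conditions: LiN(i-Pr)2, THF, –78 °C; 6, –78 °C; AcOH; n-Bu4NF, –78 → 0 °C
Reagents that add atoms: none
Why: Aldol addition of the dioxolanone enolate, in which the ketone is attacked on the face opposite the tert-butyl group (C6 becomes S), and in the lithium-bridged Zimmerman–Traxler chair the rod-like alkynyl group should sit over the dioxolanone ring while the ester points outward (C5 becomes R); buffered fluoride then cleaves the alkynyl C–Si bond in the same flask.

Step 4
Reactants: 9 methyl (2R)-2-[(2R,4S)-2-tert-butyl-4-methyl-5-oxo-1,3-dioxolan-4-yl]-2-hydroxybut-3-ynoate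
Product: 10 methyl (2R)-2-[(2R,4S)-2-tert-butyl-4-methyl-5-oxo-1,3-dioxolan-4-yl]-2-hydroxybut-3-enoate
Conditions: H2 (1 atm), Pd/CaCO3 poisoned with Pb(OAc)2, quinoline, EtOAc, 20 °C
Reagents that add atoms: none
Why: Semi-hydrogenation of a terminal alkyne over lead-poisoned palladium should stop at the alkene when hydrogen uptake is followed, and it touches no stereocentre.

Step 5
Reactants: 10 methyl (2R)-2-[(2R,4S)-2-tert-butyl-4-methyl-5-oxo-1,3-dioxolan-4-yl]-2-hydroxybut-3-enoate
Product: 11 methyl (2R)-2-[(2R,4S)-2-tert-butyl-4-methyl-5-oxo-1,3-dioxolan-4-yl]-2-[(triethylsilyl)oxy]but-3-enoate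
Conditions: Et3SiOTf, 2,6-lutidine, CH2Cl2, 0 → 40 °C
Reagents that add atoms: triethylsilyl trifluoromethanesulfonate, CC[Si](CC)(CC)OS(=O)(=O)C(F)(F)F
Why: Silylation with a silyl triflate and a hindered pyridine base is the standard way to protect a tertiary alcohol; the ether blocks retro-aldol cleavage of C5–C6 in later basic steps and distinguishes the two tertiary oxygens.

Step 6
Reactants: 11 methyl (2R)-2-[(2R,4S)-2-tert-butyl-4-methyl-5-oxo-1,3-dioxolan-4-yl]-2-[(triethylsilyl)oxy]but-3-enoate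
Product: 12 methyl (2R,3S)-2-ethenyl-3-hydroxy-3-methyl-4-oxo-2-[(triethylsilyl)oxy]hex-5-enoate
Conditions: CH2=CHMgBr (1.2 equiv), THF, –78 °C; AcOH, –78 °C; pH 7 buffer, 20 °C
Reagents that add atoms: vinylmagnesium bromide, C=C[Mg]Br
Why: Grignard mono-addition to a 1,3-dioxolan-4-one, where the acylal carbonyl is far more electrophilic than the neopentyl-type methyl ester, the magnesium hemiketal should persist at –78 °C so that the enone appears only after the quench, and the opened hemiacetal then loses pivalaldehyde.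

Step 7
Reactants: 12 methyl (2R,3S)-2-ethenyl-3-hydroxy-3-methyl-4-oxo-2-[(triethylsilyl)oxy]hex-5-enoate
Product: 13 methyl (2R,3S)-3-acetoxy-2-ethenyl-3-methyl-4-oxo-2-[(triethylsilyl)oxy]hex-5-enoate
Conditions: Ac2O, DMAP, Et3N, CH2Cl2, 20 → 40 °C
Reagents that add atoms: acetic anhydride, CC(=O)OC(C)=O
Why: DMAP-catalysed acylation, which a tertiary α-ketol hydroxyl undergoes more readily than an ordinary tertiary alcohol, while the neighbouring oxygen is already blocked as the silyl ether.

Step 8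
Reactants: 13 methyl (2R,3S)-3-acetoxy-2-ethenyl-3-methyl-4-oxo-2-[(triethylsilyl)oxy]hex-5-enoate
Product: 14 methyl (1R,5S)-5-acetoxy-5-methyl-4-oxo-1-[(triethylsilyl)oxy]cyclopent-2-ene-1-carboxylate
Conditions: RuCl2(=CHPh)(PCy3)(H2IMes) (second-generation Grubbs catalyst, 5–10 mol%), toluene, 80 °C
Reagents that add atoms: none
Why: Ring-closing metathesis of a hepta-1,6-dien-3-one to a cyclopent-2-enone, helped by the two quaternary carbons in the tether (Thorpe–Ingold effect) and driven by loss of ethylene.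

Step 9
Reactants: 14 methyl (1R,5S)-5-acetoxy-5-methyl-4-oxo-1-[(triethylsilyl)oxy]cyclopent-2-ene-1-carboxylate
Product: 15 methyl (1R,5S)-5-acetoxy-3-(hydroxymethyl)-5-methyl-4-oxo-1-[(triethylsilyl)oxy]cyclopent-2-ene-1-carboxylate
Conditions: 37% aq. HCHO, PMe3 (0.3 equiv), THF, 20 °C
Reagents that add atoms: formaldehyde, C=O
Why: Morita–Baylis–Hillman hydroxymethylation of a cyclic enone, in which the small phosphine adds reversibly to C4a, the enolate is trapped by formaldehyde at C7a and loss of the phosphine restores the enone; no centre in the molecule can epimerise.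

Step 10
Reactants: 15 methyl (1R,5S)-5-acetoxy-3-(hydroxymethyl)-5-methyl-4-oxo-1-[(triethylsilyl)oxy]cyclopent-2-ene-1-carboxylate
Product: 16 methyl (1R,5S)-5-acetoxy-3-formyl-5-methyl-4-oxo-1-[(triethylsilyl)oxy]cyclopent-2-ene-1-carboxylate
Conditions: Dess–Martin periodinane, CH2Cl2, 0 → 20 °C; used at once
Reagents that add atoms: none
Why: Dess–Martin oxidation of a primary allylic alcohol under neutral, water-free conditions suits an aldehyde that is a strong Michael acceptor, and the quaternary C5 next to C4a should slow its self-condensation.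

Step 11
Reactants: 17 p-toluenesulfonamide
Product: 18 N-sulfinyl-p-toluenesulfonamide
Conditions: SOCl2, benzene, reflux; distillation
Reagents that add atoms: thionyl chloride, O=S(Cl)Cl
Why: Condensation of a primary sulfonamide with thionyl chloride is the usual preparation of N-sulfinyl sulfonamides.

Step 12
Reactants: 16 methyl (1R,5S)-5-acetoxy-3-formyl-5-methyl-4-oxo-1-[(triethylsilyl)oxy]cyclopent-2-ene-1-carboxylate; 18 N-sulfinyl-p-toluenesulfonamide
Product: 19 methyl (1R,5S)-5-acetoxy-5-methyl-3-{(E)-[(4-methylbenzenesulfonyl)imino]methyl}-4-oxo-1-[(triethylsilyl)oxy]cyclopent-2-ene-1-carboxylate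
Conditions: BF3·OEt2 (10 mol%), CH2Cl2, 0 → 20 °C; 2,6-lutidine (0.15 equiv); evaporation, crude used
Reagents that add atoms: none
Why: Imination of an aldehyde with an N-sulfinyl sulfonamide ([2+2] addition of C=O to N=S, then cycloreversion with loss of SO2) should give the N-sulfonyl imine without water or a free amine nucleophile, which this doubly activated acceptor would not tolerate.

Step 13
Reactants: 19 methyl (1R,5S)-5-acetoxy-5-methyl-3-{(E)-[(4-methylbenzenesulfonyl)imino]methyl}-4-oxo-1-[(triethylsilyl)oxy]cyclopent-2-ene-1-carboxylate; 20 2-methoxypropene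
Product: 23 methyl (5R,6S)-6-acetoxy-3,6-dimethyl-7-oxo-5-[(triethylsilyl)oxy]-6,7-dihydro-5H-cyclopenta[c]pyridine-5-carboxylate, via cycloadduct 21 (not isolated), via dihydropyridine 22 (not isolated)
Conditions: 20 (10 equiv), CH2Cl2, 0 → 25 °C; then DBU (3 equiv), THF, 25 → 50 °C
Reagents that add atoms: none
Why: The N-sulfonyl 1-azadiene N2=C1–C7a=C4a, made electron-poor by the sulfonyl group and by the C7 ketone on C7a, should undergo an inverse-electron-demand hetero-Diels–Alder reaction with the enol ether, whose CH2 bonds to C4a while nitrogen bonds to the methoxy-bearing carbon; the path is concerted but asynchronous or stepwise through a zwitterion, and both give the same six-membered ring (a [4+2] closure, or 6-exo-trig attack of nitrogen on the oxocarbenium carbon if stepwise). The closest known reaction type is the cycloaddition of N-sulfonyl-1-aza-1,3-butadienes carrying an acyl or ester group on the central carbon with enol ethers, followed by base-induced elimination to pyridines. DBU then removes the acidic C4a–H, toluenesulfinate leaves from nitrogen in a 1,4-elimination to give 22, and loss of methanol aromatises the ring. The transient centres at C3 and C4a are erased, so endo/exo and facial selectivity do not matter and no new stereocentre remains. The step needs regioselectivity and periselectivity: the polarisation of both partners places the methyl-bearing carbon at C3, and the C7 carbonyl cannot act as an oxadiene because the ring holds it s-trans to C7a=C4a. C5 and C6 are quaternary, non-enolisable spectators, and the silyl ether prevents retro-aldol opening under DBU.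

Step 14
Reactants: 23 methyl (5R,6S)-6-acetoxy-3,6-dimethyl-7-oxo-5-[(triethylsilyl)oxy]-6,7-dihydro-5H-cyclopenta[c]pyridine-5-carboxylate
Product: 24 methyl (5R,6S)-6-acetoxy-3-formyl-6-methyl-7-oxo-5-[(triethylsilyl)oxy]-6,7-dihydro-5H-cyclopenta[c]pyridine-5-carboxylate
Conditions: SeO2 (1.5 equiv), 1,4-dioxane, 90 °C
Reagents that add atoms: selenium dioxide, O=[Se]=O
Why: Riley oxidation of a 2-methylpyridine to the pyridine-2-carbaldehyde, where the C3 methyl group (ortho to nitrogen, para to the acyl-bearing C7a) is the only activated C–H position because C6 is quaternary and the ketone has no α-hydrogen.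

Step 15
Reactants: 25 (S)-2-methylbutan-1-ol; 26 ethyl 2-(triphenylphosphoranylidene)propanoate
Product: 28 ethyl (2E,4S)-2,4-dimethylhex-2-enoate, via aldehyde 27 (not isolated)
Conditions: TEMPO (10 mol%), PhI(OAc)2, CH2Cl2, 20 °C; then 26, 20 °C
Reagents that add atoms: none
Why: TEMPO/PhI(OAc)2 oxidation followed in the same flask by Wittig olefination with a stabilised ylide should give the E-trisubstituted ester without isolating the volatile, easily racemised α-branched aldehyde.

Step 16
Reactants: 28 ethyl (2E,4S)-2,4-dimethylhex-2-enoate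
Product: 29 (2E,4S)-2,4-dimethylhex-2-en-1-ol
Conditions: i-Bu2AlH (2.2 equiv), CH2Cl2, –78 °C; aq. KNaC4H4O6
Reagents that add atoms: none
Why: 1,2-Reduction of an α,β-unsaturated ester with i-Bu2AlH gives the allylic alcohol and leaves the alkene and the stereocentre untouched.

Step 17
Reactants: 29 (2E,4S)-2,4-dimethylhex-2-en-1-ol; 30 1-phenyl-1H-tetrazole-5-thiol
Product: 31 5-{[(2E,4S)-2,4-dimethylhex-2-en-1-yl]sulfanyl}-1-phenyl-1H-tetrazole
Conditions: PPh3, DIAD, THF, 0 → 20 °C
Reagents that add atoms: none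
Why: Mitsunobu thioetherification of a primary allylic alcohol with the acidic tetrazole thiol should proceed by direct SN2 displacement at the unhindered CH2.

Step 18
Reactants: 31 5-{[(2E,4S)-2,4-dimethylhex-2-en-1-yl]sulfanyl}-1-phenyl-1H-tetrazole
Product: 32 5-{[(2E,4S)-2,4-dimethylhex-2-en-1-yl]sulfonyl}-1-phenyl-1H-tetrazole
Conditions: (NH4)6Mo7O24·4H2O (10 mol%), 30% H2O2, EtOH, 0 → 20 °C
Reagents that add atoms: hydrogen peroxide, OO
Why: Molybdate-catalysed peroxide oxidation should convert the tetrazolyl sulfide into the sulfone faster than it epoxidises the trisubstituted alkene.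

Step 19
Reactants: 32 5-{[(2E,4S)-2,4-dimethylhex-2-en-1-yl]sulfonyl}-1-phenyl-1H-tetrazole; 24 methyl (5R,6S)-6-acetoxy-3-formyl-6-methyl-7-oxo-5-[(triethylsilyl)oxy]-6,7-dihydro-5H-cyclopenta[c]pyridine-5-carboxylate
Product: 34 methyl (5R,6S)-6-acetoxy-3-[(1E,3E,5S)-3,5-dimethylhepta-1,3-dien-1-yl]-6-methyl-7-oxo-5-[(triethylsilyl)oxy]-6,7-dihydro-5H-cyclopenta[c]pyridine-5-carboxylate, via sulfonyl carbanion 33 (not isolated)
Conditions: 32 (1.2 equiv), KN(SiMe3)2 (1.15 equiv), DME, –78 °C, 20 min; then 24, –78 → 20 °C; aq. NH4Cl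
Reagents that add atoms: none
Why: Julia–Kocienski olefination, in which the pre-formed allylic sulfonyl anion adds to the aldehyde, Smiles rearrangement and loss of SO2 and tetrazolate follow, and the phenyltetrazolyl sulfone with a potassium counter-ion in DME should favour the E-alkene, here also the conjugated, more stable isomer; pre-metalation keeps free base away from the acetate and ketone of 24.

Step 20
Reactants: 34 methyl (5R,6S)-6-acetoxy-3-[(1E,3E,5S)-3,5-dimethylhepta-1,3-dien-1-yl]-6-methyl-7-oxo-5-[(triethylsilyl)oxy]-6,7-dihydro-5H-cyclopenta[c]pyridine-5-carboxylate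
Product: 35 methyl (5R,6S)-6-acetoxy-3-[(1E,3E,5S)-3,5-dimethylhepta-1,3-dien-1-yl]-5-hydroxy-6-methyl-7-oxo-6,7-dihydro-5H-cyclopenta[c]pyridine-5-carboxylate
Conditions: HF·pyridine, pyridine, THF, 0 → 20 °C
Reagents that add atoms: none
Why: Buffered fluoride desilylation of the tertiary triethylsilyl ether is not basic enough to move the acetate onto the trans-disposed C5 hydroxyl or to open the β-hydroxy ketone by retro-aldol cleavage.

**Compound list**

1 | (R)-lactic acid | C[C@@H](O)C(=O)O | starting material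
2 | (2R,5R)-2-tert-butyl-5-methyl-1,3-dioxolan-4-one | C[C@H]1O[C@@H](C(C)(C)C)OC1=O | intermediate
3 | (trimethylsilyl)acetylene | C#C[Si](C)(C)C | starting material
4 | dimethyl oxalate | COC(=O)C(=O)OC | starting material
5 | lithium (trimethylsilyl)acetylide | [Li+].[C-]#C[Si](C)(C)C | intermediate
6 | methyl 2-oxo-4-(trimethylsilyl)but-3-ynoate | COC(=O)C(=O)C#C[Si](C)(C)C | intermediate
7 | lithium (2R)-2-tert-butyl-5-methyl-1,3-dioxol-4-olate (enolate of 2) | CC1=C([O-])O[C@H](C(C)(C)C)O1.[Li+] | intermediate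
8 | methyl (2R)-2-[(2R,4S)-2-tert-butyl-4-methyl-5-oxo-1,3-dioxolan-4-yl]-2-hydroxy-4-(trimethylsilyl)but-3-ynoate | C[C@@]1([C@@](O)(C(=O)OC)C#C[Si](C)(C)C)O[C@@H](C(C)(C)C)OC1=O | intermediate
9 | methyl (2R)-2-[(2R,4S)-2-tert-butyl-4-methyl-5-oxo-1,3-dioxolan-4-yl]-2-hydroxybut-3-ynoate | C[C@@]1([C@@](O)(C(=O)OC)C#C)O[C@@H](C(C)(C)C)OC1=O | intermediate
10 | methyl (2R)-2-[(2R,4S)-2-tert-butyl-4-methyl-5-oxo-1,3-dioxolan-4-yl]-2-hydroxybut-3-enoate | C[C@@]1([C@@](O)(C(=O)OC)C=C)O[C@@H](C(C)(C)C)OC1=O | intermediate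
11 | methyl (2R)-2-[(2R,4S)-2-tert-butyl-4-methyl-5-oxo-1,3-dioxolan-4-yl]-2-[(triethylsilyl)oxy]but-3-enoate | C[C@@]1([C@@](O[Si](CC)(CC)CC)(C(=O)OC)C=C)O[C@@H](C(C)(C)C)OC1=O | intermediate
12 | methyl (2R,3S)-2-ethenyl-3-hydroxy-3-methyl-4-oxo-2-[(triethylsilyl)oxy]hex-5-enoate | C=CC(=O)[C@@](C)(O)[C@@](C=C)(O[Si](CC)(CC)CC)C(=O)OC | intermediate
13 | methyl (2R,3S)-3-acetoxy-2-ethenyl-3-methyl-4-oxo-2-[(triethylsilyl)oxy]hex-5-enoate | C=CC(=O)[C@@](C)(OC(C)=O)[C@@](C=C)(O[Si](CC)(CC)CC)C(=O)OC | intermediate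
14 | methyl (1R,5S)-5-acetoxy-5-methyl-4-oxo-1-[(triethylsilyl)oxy]cyclopent-2-ene-1-carboxylate | C1=CC(=O)[C@@](C)(OC(C)=O)[C@@]1(O[Si](CC)(CC)CC)C(=O)OC | intermediate
15 | methyl (1R,5S)-5-acetoxy-3-(hydroxymethyl)-5-methyl-4-oxo-1-[(triethylsilyl)oxy]cyclopent-2-ene-1-carboxylate | C1=C(CO)C(=O)[C@@](C)(OC(C)=O)[C@@]1(O[Si](CC)(CC)CC)C(=O)OC | intermediate
16 | methyl (1R,5S)-5-acetoxy-3-formyl-5-methyl-4-oxo-1-[(triethylsilyl)oxy]cyclopent-2-ene-1-carboxylate | C1=C(C=O)C(=O)[C@@](C)(OC(C)=O)[C@@]1(O[Si](CC)(CC)CC)C(=O)OC | intermediate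
17 | p-toluenesulfonamide | Cc1ccc(cc1)S(N)(=O)=O | starting material
18 | N-sulfinyl-p-toluenesulfonamide | Cc1ccc(cc1)S(=O)(=O)N=S=O | intermediate
19 | methyl (1R,5S)-5-acetoxy-5-methyl-3-{(E)-[(4-methylbenzenesulfonyl)imino]methyl}-4-oxo-1-[(triethylsilyl)oxy]cyclopent-2-ene-1-carboxylate | C1=C(/C=N/S(=O)(=O)c2ccc(C)cc2)C(=O)[C@@](C)(OC(C)=O)[C@@]1(O[Si](CC)(CC)CC)C(=O)OC | intermediate
20 | 2-methoxypropene | COC(C)=C | starting material
21 | methyl (5R,6S)-6-acetoxy-3-methoxy-3,6-dimethyl-2-(4-methylbenzenesulfonyl)-7-oxo-5-[(triethylsilyl)oxy]-2,3,4,4a,6,7-hexahydro-5H-cyclopenta[c]pyridine-5-carboxylate (C3 and C4a unassigned) | COC1(C)CC2C(=CN1S(=O)(=O)c1ccc(C)cc1)C(=O)[C@@](C)(OC(C)=O)[C@@]2(O[Si](CC)(CC)CC)C(=O)OC | intermediate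
22 | methyl (5R,6S)-6-acetoxy-3-methoxy-3,6-dimethyl-7-oxo-5-[(triethylsilyl)oxy]-3,4,6,7-tetrahydro-5H-cyclopenta[c]pyridine-5-carboxylate (C3 unassigned) | COC1(C)CC2=C(C=N1)C(=O)[C@@](C)(OC(C)=O)[C@@]2(O[Si](CC)(CC)CC)C(=O)OC | intermediate
23 | methyl (5R,6S)-6-acetoxy-3,6-dimethyl-7-oxo-5-[(triethylsilyl)oxy]-6,7-dihydro-5H-cyclopenta[c]pyridine-5-carboxylate | Cc1cc2c(cn1)C(=O)[C@@](C)(OC(C)=O)[C@@]2(O[Si](CC)(CC)CC)C(=O)OC | intermediate
24 | methyl (5R,6S)-6-acetoxy-3-formyl-6-methyl-7-oxo-5-[(triethylsilyl)oxy]-6,7-dihydro-5H-cyclopenta[c]pyridine-5-carboxylate | O=Cc1cc2c(cn1)C(=O)[C@@](C)(OC(C)=O)[C@@]2(O[Si](CC)(CC)CC)C(=O)OC | intermediate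
25 | (S)-2-methylbutan-1-ol | CC[C@H](C)CO | starting material
26 | ethyl 2-(triphenylphosphoranylidene)propanoate | CCOC(=O)C(C)=P(c1ccccc1)(c1ccccc1)c1ccccc1 | starting material
27 | (S)-2-methylbutanal | CC[C@H](C)C=O | intermediate
28 | ethyl (2E,4S)-2,4-dimethylhex-2-enoate | CC[C@H](C)/C=C(C)/C(=O)OCC | intermediate
29 | (2E,4S)-2,4-dimethylhex-2-en-1-ol | CC[C@H](C)/C=C(C)/CO | intermediate
30 | 1-phenyl-1H-tetrazole-5-thiol | Sc1nnnn1-c1ccccc1 | starting material
31 | 5-{[(2E,4S)-2,4-dimethylhex-2-en-1-yl]sulfanyl}-1-phenyl-1H-tetrazole | CC[C@H](C)/C=C(C)/CSc1nnnn1-c1ccccc1 | intermediate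
32 | 5-{[(2E,4S)-2,4-dimethylhex-2-en-1-yl]sulfonyl}-1-phenyl-1H-tetrazole | CC[C@H](C)/C=C(C)/CS(=O)(=O)c1nnnn1-c1ccccc1 | intermediate
33 | potassium salt of the α-sulfonyl carbanion of 32 | CC[C@H](C)/C=C(C)/[CH-]S(=O)(=O)c1nnnn1-c1ccccc1.[K+] | intermediate
34 | methyl (5R,6S)-6-acetoxy-3-[(1E,3E,5S)-3,5-dimethylhepta-1,3-dien-1-yl]-6-methyl-7-oxo-5-[(triethylsilyl)oxy]-6,7-dihydro-5H-cyclopenta[c]pyridine-5-carboxylate | CC[C@H](C)/C=C(C)/C=C/c1cc2c(cn1)C(=O)[C@@](C)(OC(C)=O)[C@@]2(O[Si](CC)(CC)CC)C(=O)OC | intermediate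
35 | methyl (5R,6S)-6-acetoxy-3-[(1E,3E,5S)-3,5-dimethylhepta-1,3-dien-1-yl]-5-hydroxy-6-methyl-7-oxo-6,7-dihydro-5H-cyclopenta[c]pyridine-5-carboxylate | CC[C@H](C)/C=C(C)/C=C/c1cc2c(cn1)C(=O)[C@@](C)(OC(C)=O)[C@@]2(O)C(=O)OC | target

**Step count**

Total: 20 steps. Longest linear sequence: 14 steps from (R)-lactic acid (steps 1, 3–10, 12–14, 19, 20).

**Steps most likely to fail**

Step 3. The two faces of the ketone may not be told apart in the aldol transition state, with ester and alkynyl group exchanging the outward and the over-ring positions, so that the C5 epimer forms alongside. The alkoxide may also revert by retro-aldol cleavage if it warms before protonation. Fallback: C5 is set by nucleophilic addition to a ketone instead of by the aldol. Setting out from 2, the enolate 7 is C-acylated with methyl chlorooxoacetate at –78 °C, again opposite the tert-butyl group, to give the α-keto ester methyl 2-[(2R,4S)-2-tert-butyl-4-methyl-5-oxo-1,3-dioxolan-4-yl]-2-oxoacetate F1. Lithium acetylide 5 is then added to the ketone of F1 at –78 °C. A polar Felkin–Anh approach, anti to the ring C–O bond and past the flat ring carbonyl carbon instead of the methyl group, should give the 5R carbinol 8. Buffered n-Bu4NF then returns the material to the route at 9.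

Step 9. Addition of the phosphine to C4a, next to the fully substituted C5, may be too slow, and long exposure to the aqueous basic medium may cleave the acetate. Fallback: C1 is brought in before the ring is closed. Setting out from 11, 2-lithio-3,3-diethoxyprop-1-ene (from 2-bromo-3,3-diethoxyprop-1-ene and t-BuLi, –78 °C) opens the dioxolanone as in step 6 to give methyl (2R,3S)-5-(diethoxymethyl)-2-ethenyl-3-hydroxy-3-methyl-4-oxo-2-[(triethylsilyl)oxy]hex-5-enoate F2. Acetylation as in step 7 gives methyl (2R,3S)-3-acetoxy-5-(diethoxymethyl)-2-ethenyl-3-methyl-4-oxo-2-[(triethylsilyl)oxy]hex-5-enoate F3. Ring-closing metathesis with RuCl2(=CHPh)(PCy3)(H2IMes), now forming a trisubstituted alkene and so run hotter, gives methyl (1R,5S)-5-acetoxy-3-(diethoxymethyl)-5-methyl-4-oxo-1-[(triethylsilyl)oxy]cyclopent-2-ene-1-carboxylate F4. Mild acetal hydrolysis (oxalic acid on wet silica, CH2Cl2) gives 16, where the route is rejoined.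

Step 13. The azadiene 19 may hydrolyse or oligomerise before it is intercepted, or the enol ether may attack the imine carbon C1 (Mannich or imino-ene path) because C4a is shielded by the neighbouring quaternary C5. Fallback: the pyridine ring is built stepwise from a 1,5-dicarbonyl compound. Setting out from 16, Mukaiyama–Michael addition of 2-(trimethylsilyloxy)propene to C4a (Sc(OTf)3 cat., CH2Cl2, –78 °C, aqueous work-up) gives methyl (1R,2S)-2-acetoxy-4-formyl-2-methyl-3-oxo-5-(2-oxopropyl)-1-[(triethylsilyl)oxy]cyclopentane-1-carboxylate F5. Condensation with NH2OH·HCl and NaOAc in EtOH at 60 °C closes the ring and aromatises it by loss of water to give 23, where the route is rejoined.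

**Further compounds**

F1 | step 3 | methyl 2-[(2R,4S)-2-tert-butyl-4-methyl-5-oxo-1,3-dioxolan-4-yl]-2-oxoacetate | C[C@@]1(C(=O)C(=O)OC)O[C@@H](C(C)(C)C)OC1=O
F2 | step 9 | methyl (2R,3S)-5-(diethoxymethyl)-2-ethenyl-3-hydroxy-3-methyl-4-oxo-2-[(triethylsilyl)oxy]hex-5-enoate | CCOC(OCC)C(=C)C(=O)[C@@](C)(O)[C@@](C=C)(O[Si](CC)(CC)CC)C(=O)OC
F3 | step 9 | methyl (2R,3S)-3-acetoxy-5-(diethoxymethyl)-2-ethenyl-3-methyl-4-oxo-2-[(triethylsilyl)oxy]hex-5-enoate | CCOC(OCC)C(=C)C(=O)[C@@](C)(OC(C)=O)[C@@](C=C)(O[Si](CC)(CC)CC)C(=O)OC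
F4 | step 9 | methyl (1R,5S)-5-acetoxy-3-(diethoxymethyl)-5-methyl-4-oxo-1-[(triethylsilyl)oxy]cyclopent-2-ene-1-carboxylate | C1=C(C(OCC)OCC)C(=O)[C@@](C)(OC(C)=O)[C@@]1(O[Si](CC)(CC)CC)C(=O)OC
F5 | step 13 | methyl (1R,2S)-2-acetoxy-4-formyl-2-methyl-3-oxo-5-(2-oxopropyl)-1-[(triethylsilyl)oxy]cyclopentane-1-carboxylate | CC(=O)CC1C(C=O)C(=O)[C@@](C)(OC(C)=O)[C@@]1(O[Si](CC)(CC)CC)C(=O)OC
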